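The forecaster and a bench chemist read the same two earlier runs of a ligand exchange and disagree on one point: is the flask below still moving at its asked time?

all flasks: starting complex 20 mM
- maple: incoming ligand 6 mM; leaving ligand 20 mM; run made earlier
- elm: incoming ligand 24 mM; leaving ligand 20 mM; run made earlier
- flask: incoming ligand 12.0 mM; leaving ligand 20.0 mM; time 8.0 d

| run | time / d | starting complex / % | complex with three exchanged / % |
|---|---|---|---|
| maple | 0.833 | 85 | 0 |
| maple | 2.50 | 84 | 1 |
| maple | 4.00 | 81 | 2 |
| maple | 6.00 | 81 | 4 |
| maple | 10.0 | 85 | 1 |
| elm | 2.08 | 52 | 3 |
| elm | 4.00 | 55 | 4 |
| elm | 6.00 | 53 | 5 |
| elm | 8.00 | 51 | 7 |
| elm | 10.0 | 54 | 7 |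

(each reading ± 1.5 percentage points)

- the reaction counts as stopped when no species that holds the starting complex changes by six tenths of a point or more over the second half of the time

* at 8.0 d, what has stopped the reaction, if anything has (the incoming ligand has run out first / it is still moving / forward and back rates have come level / all of the starting complex has reacted)
* share of the starting complex used up at 8.0 d
* complex with three exchanged at 8.0 d, in percent of the starting complex charged
* complex with one exchanged at 8.0 d, in percent of the starting complex charged

The forecaster points to the elm run, where complex with three exchanged climbs 4 percentage points from first reading to last. The bench chemist points to the starting complex, which reads 85% first and 85% last in the maple run, and 52% and 54% in the elm run, against a scatter of 1.5 points.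

She asks what the end state must be. Averaged over the readings, the maple run lost 16.8% of its starting complex, or 3.36 mM, and the elm run lost 47.0%, or 9.40 mM. She counts each reacted complex as having taken one incoming ligand and given one leaving ligand. She then multiplies the reacted amount by the leaving ligand present and divides by the starting complex left times the incoming ligand left. This gives 1.79 for the maple run and 1.79 for the elm run, although their incoming ligand differs, 6 mM against 24 mM. Their mean, 1.79, is her balance number, an apparent equilibrium constant.

Solved for the flask, that number gives 5.91 mM reacted, a share of 29.6%. Since the starting complex reads flat from the first reading in both runs, she calls the flask level.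

The forecast says it is still moving, with 29% used up (26% to 33%), 4.2% of complex with three exchanged and 24.8% of complex with one exchanged: “Mc still gains about 2 points over the last 4 d, so the reaction is still moving.”

The simulation answers that forward and back rates have come level, with 27.7% used up, 1.63% of complex with three exchanged and 15.4% of complex with one exchanged.

    starting complex + incoming ligand ⇌ leaving ligand + complex with one exchanged (K = 1.80, k = 0.180 L mol⁻¹ min⁻¹)
    complex with one exchanged + incoming ligand ⇌ leaving ligand + complex with two exchanged (K = 5.10, k = 0.0590 L mol⁻¹ min⁻¹)
    complex with two exchanged + incoming ligand ⇌ leaving ligand + complex with three exchanged (K = 1.50, k = 0.350 L mol⁻¹ min⁻¹)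
    complex with three exchanged ⇌ isomer of the product (K = 1.10, k = 1.60 × 10⁻⁴ min⁻¹)

The flask does move in its first days: complex with one exchanged falls from 21.5% at 0.800 d to 15.8% at 4.00 d, and it stands at 15.2% at 80.0 d. The bench chemist's share for the flask lies 1.9 points above the simulated one. With 7.2 mM of incoming ligand in a neighbouring flask, the balance number gives 3.93 mM reacted, a share of 19.6%. That neighbouring flask has 18.3% of its starting complex used up, and 29% of its incoming ligand is still unbound at 8.00 d.

Readings and results stem from a simulated flask with constants of no real substance; scatter was added.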